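**Plan**

- Retrosynthesis: the enal C=C is cut first (Wittig), then the dioxane ring is opened in one stroke across C7′–C8′ and across the O–aryl bond of the C8′ oxygen. This leaves an α-aryloxy(aryl)acetic acid and a glyceraldehyde unit whose extra carbon is later excised. The remaining C7′–O ether is cut last (Mitsunobu).
- Forward: the two arenes are joined through the C7′–O ether, and the dioxane ring closes in the key step by decarboxylative carbanion addition to the aldehyde followed by fluoride displacement by the alkoxide so formed. Then C9 is trimmed to CH2OH and the ester is extended to the enal.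
- Enabling feature: C7′ is benzylic and α to a ring oxygen, so a carboxyl group there is a traceless carbanion handle. The aromatic carbon that receives the C8′ oxygen lies para to the carbon that carries the C3 side chain, so with an ester there a fluorine at that position is SNAr-active. The free 4-OH para to C7′ makes C7′ epimerisable via a p-quinone methide.
- Stereochemistry: C8′ comes from Felkin–Anh addition to chiral-pool (S)-glyceraldehyde acetonide, whose own stereocentre is excised after it has allowed diastereomer separation. C7′ is funnelled to the trans isomer by thermodynamic equilibration.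

Key step: step 5

Remarks: SEM = 2-(trimethylsilyl)ethoxymethyl. Mandelate 4 is used as the racemate, because its stereocentre (C7′) becomes a planar carbanion in step 5 and is equilibrated in step 6. Aldehyde 8 is commercial and is used freshly distilled.

**Route**

Step 1
Reactants: 1 methyl 4-fluoro-3-methoxybenzoate
Product: 3 methyl 4-fluoro-3-hydroxy-5-methoxybenzoate, via aryl pinacol boronate 2 (not isolated)
Conditions: [Ir(OMe)(cod)]2 (1.5 mol%), dtbpy (3 mol%), B2pin2 (1.0 equiv), THF, 80 °C; then Oxone, acetone/H2O, 0 °C to rt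
Reagents that add atoms: bis(pinacolato)diboron, CC1(C)OB(OC1(C)C)B1OC(C)(C)C(C)(C)O1 (boron group of intermediate 2 only); Oxone (potassium peroxymonosulfate), [K+].[O-]S(=O)(=O)OO (phenol oxygen of 3)
Why: Iridium-catalysed C–H borylation is sterically governed and should take the only C–H not flanked by a large group (C5, ortho to the small fluorine), and the boronate is oxidised in the same pot to the phenol (borylation–oxidation sequence).

Step 2
Reactants: 4 ethyl 4-hydroxy-3-methoxymandelate (racemic)
Product: 5 ethyl 2-hydroxy-2-[3-methoxy-4-(SEM-oxy)phenyl]acetate (racemic)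
Conditions: SEMCl (1.1 equiv), K2CO3, DMF, 0 °C to rt
Reagents that add atoms: 2-(trimethylsilyl)ethoxymethyl chloride, C[Si](C)(C)CCOCCl
Why: Carbonate deprotonates only the phenol, so the phenoxide is alkylated selectively over the secondary alcohol (Williamson-type acetal formation).

Step 3
Reactants: 5 ethyl 2-hydroxy-2-[3-methoxy-4-(SEM-oxy)phenyl]acetate; 3 methyl 4-fluoro-3-hydroxy-5-methoxybenzoate
Product: 6 ethyl 2-[2-fluoro-3-methoxy-5-(methoxycarbonyl)phenoxy]-2-[3-methoxy-4-(SEM-oxy)phenyl]acetate (racemic)
Conditions: PPh3, DIAD, THF, 0 °C to rt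
Reagents that add atoms: none
Why: Mitsunobu etherification of a mandelate ester with a phenol forms the C7′–O–aryl bond; the stereocentre is formed racemic, which is harmless here.

Step 4
Reactants: 6 ethyl 2-[2-fluoro-3-methoxy-5-(methoxycarbonyl)phenoxy]-2-[3-methoxy-4-(SEM-oxy)phenyl]acetate
Product: 7 2-[2-fluoro-3-methoxy-5-(methoxycarbonyl)phenoxy]-2-[3-methoxy-4-(SEM-oxy)phenyl]acetic acid (racemic)
Conditions: LiOH·H2O (1.1 equiv), THF/H2O, 0 °C; then 0.5 M HCl to pH 3
Reagents that add atoms: lithium hydroxide, [Li+].[OH-]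
Why: Saponification with one equivalent of hydroxide at 0 °C should take the α-aryloxy aliphatic ester, which is far more electrophilic than the methyl benzoate.

Step 5
Reactants: 7 2-[2-fluoro-3-methoxy-5-(methoxycarbonyl)phenoxy]-2-[3-methoxy-4-(SEM-oxy)phenyl]acetic acid; 8 (S)-2,2-dimethyl-1,3-dioxolane-4-carbaldehyde
Product: 10 methyl (3R)-3-[(4S)-2,2-dimethyl-1,3-dioxolan-4-yl]-5-methoxy-2-[3-methoxy-4-(SEM-oxy)phenyl]-2,3-dihydro-1,4-benzodioxine-7-carboxylate as a mixture of C2 epimers, via open-chain cesium alkoxide 9 (not isolated)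
Conditions: Cs2CO3 (0.5 equiv), DMA, rt, 4 Å MS; then 8 (3 equiv), 3DPAFIPN (3 mol%), 450 nm LEDs, 20 °C; then 50 °C (dark)
Reagents that add atoms: none
Why: Proposed new method: the excited cyanoarene photocatalyst oxidises the cesium carboxylate of 7, loss of CO2 gives the α-aryloxybenzyl radical at C7′, and the reduced photocatalyst converts it into the cesium carbanion (radical–polar crossover); this adds to the aldehyde carbon of 8 (C7′–C8′ bond), and the cesium alkoxide so formed displaces the fluoride on the carbon para to the ester through a Meisenheimer adduct (O–aryl bond), so that one event closes the dioxane ring. The closest known reaction types are the photocatalytic decarboxylative benzylation of aliphatic aldehydes with arylacetates via carbanions and the intramolecular SNAr etherification of activated fluoroarenes; new here are the α-aryloxy substituent on the carbanion and the use of the alkoxide in situ. The ring closes in the 6-exo-trig mode (ipso attack on the C–F carbon, fluoride as leaving group). C8′ is set by Felkin–Anh addition to the α-alkoxy aldehyde (dioxolane C–O bond anti to the incoming carbanion, giving the 2,3-anti adduct, which has the spatial arrangement of 8′S in the target although its descriptor here is R); C7′ arises without control as both epimers and is corrected in step 6; the dioxolane carbon comes unchanged from 8. The step needs chemoselectivity of the carbanion for the aldehyde over the methyl ester and the C–F carbon, which the excess of the far more electrophilic aldehyde should secure, and regioselectivity of ring closure, which the single fluorine para to the ester secures. Because the alkoxide is consumed intramolecularly as it forms, no base should accumulate that could epimerise 8.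

Step 6
Reactants: 10 methyl (3R)-3-[(4S)-2,2-dimethyl-1,3-dioxolan-4-yl]-5-methoxy-2-[3-methoxy-4-(SEM-oxy)phenyl]-2,3-dihydro-1,4-benzodioxine-7-carboxylate (C2 epimer mixture)
Product: 11 methyl (2S,3R)-3-[(4S)-2,2-dimethyl-1,3-dioxolan-4-yl]-2-(4-hydroxy-3-methoxyphenyl)-5-methoxy-2,3-dihydro-1,4-benzodioxine-7-carboxylate (trans)
Conditions: TBAF (4 equiv, dried over 4 Å MS), THF, 65 °C; aqueous work-up; chromatography
Reagents that add atoms: none
Why: Fluoride fragments the SEM acetal to the tetrabutylammonium phenoxide, which opens the C7′–O bond by retro-oxa-1,6-addition to the p-quinone methide and re-closes reversibly (the reaction type of the base-mediated C2 epimerisation of catechins), so thermodynamic control should place the aryl group trans (diequatorial) to the C8′ substituent and set C7′ as S, while the trans isomer descending from the minor C8′ epimer of step 5 is a diastereomer because of the dioxolane stereocentre and is removed by chromatography.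

Step 7
Reactants: 11 methyl (2S,3R)-3-[(4S)-2,2-dimethyl-1,3-dioxolan-4-yl]-2-(4-hydroxy-3-methoxyphenyl)-5-methoxy-2,3-dihydro-1,4-benzodioxine-7-carboxylate
Product: 12 methyl (2S,3S)-3-[(1S)-1,2-dihydroxyethyl]-2-(4-hydroxy-3-methoxyphenyl)-5-methoxy-2,3-dihydro-1,4-benzodioxine-7-carboxylate
Conditions: AcOH/H2O (7:3), 40 °C
Reagents that add atoms: none
Why: Mild acid hydrolysis of the terminal isopropylidene acetal leaves the ester and the stereocentres untouched; any acid-induced re-equilibration at C7′ could only lead to the same trans isomer.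

Step 8
Reactants: 12 methyl (2S,3S)-3-[(1S)-1,2-dihydroxyethyl]-2-(4-hydroxy-3-methoxyphenyl)-5-methoxy-2,3-dihydro-1,4-benzodioxine-7-carboxylate
Product: 14 4-[(2S,3S)-3,7-bis(hydroxymethyl)-5-methoxy-2,3-dihydro-1,4-benzodioxin-2-yl]-2-methoxyphenol, via α-aryloxy aldehyde 13 (not isolated)
Conditions: NaIO4 (1.1 equiv), THF/pH 7 buffer, 0 °C, 15 min; extraction; then LiAlH4, THF, 0 °C to rt; Rochelle salt work-up
Reagents that add atoms: none
Why: Malaprade glycol cleavage excises the stereodirecting carbon as formaldehyde and leaves C9 as an aldehyde, which LiAlH4 reduces at once together with the methyl ester before C8′ can epimerise; C8′ keeps its geometry and goes from R in 13 back to S by the change of CIP priorities.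

Step 9
Reactants: 14 4-[(2S,3S)-3,7-bis(hydroxymethyl)-5-methoxy-2,3-dihydro-1,4-benzodioxin-2-yl]-2-methoxyphenol
Product: 15 (2S,3S)-3-(hydroxymethyl)-2-(4-hydroxy-3-methoxyphenyl)-5-methoxy-2,3-dihydro-1,4-benzodioxine-7-carbaldehyde
Conditions: activated MnO2 (10 equiv), CH2Cl2/acetone, rt
Reagents that add atoms: none
Why: Manganese dioxide oxidises the benzylic alcohol chemoselectively and should leave the saturated primary alcohol at C9 untouched.

Step 10
Reactants: 15 (2S,3S)-3-(hydroxymethyl)-2-(4-hydroxy-3-methoxyphenyl)-5-methoxy-2,3-dihydro-1,4-benzodioxine-7-carbaldehyde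
Product: 16 (7′S,8′S)-nocomtal
Conditions: Ph3P=CHCHO (1.3 equiv), toluene, 80 °C
Reagents that add atoms: (triphenylphosphoranylidene)acetaldehyde, O=CC=P(c1ccccc1)(c1ccccc1)c1ccccc1
Why: Wittig reaction with the stabilised formyl ylide gives the (E)-enal, tolerates the free phenol and alcohol, and does not touch the stereocentres.

**Compound list**

1 | methyl 4-fluoro-3-methoxybenzoate | COC(=O)c1ccc(F)c(OC)c1 | starting material
2 | methyl 4-fluoro-3-methoxy-5-(4,4,5,5-tetramethyl-1,3,2-dioxaborolan-2-yl)benzoate | COC(=O)c1cc(OC)c(F)c(B2OC(C)(C)C(C)(C)O2)c1 | intermediate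
3 | methyl 4-fluoro-3-hydroxy-5-methoxybenzoate | COC(=O)c1cc(O)c(F)c(OC)c1 | intermediate
4 | ethyl 4-hydroxy-3-methoxymandelate (racemic) | CCOC(=O)C(O)c1ccc(O)c(OC)c1 | starting material
5 | ethyl 2-hydroxy-2-[3-methoxy-4-(SEM-oxy)phenyl]acetate (racemic) | CCOC(=O)C(O)c1ccc(OCOCC[Si](C)(C)C)c(OC)c1 | intermediate
6 | ethyl 2-[2-fluoro-3-methoxy-5-(methoxycarbonyl)phenoxy]-2-[3-methoxy-4-(SEM-oxy)phenyl]acetate (racemic) | CCOC(=O)C(Oc1cc(C(=O)OC)cc(OC)c1F)c1ccc(OCOCC[Si](C)(C)C)c(OC)c1 | intermediate
7 | 2-[2-fluoro-3-methoxy-5-(methoxycarbonyl)phenoxy]-2-[3-methoxy-4-(SEM-oxy)phenyl]acetic acid (racemic) | OC(=O)C(Oc1cc(C(=O)OC)cc(OC)c1F)c1ccc(OCOCC[Si](C)(C)C)c(OC)c1 | intermediate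
8 | (S)-2,2-dimethyl-1,3-dioxolane-4-carbaldehyde | O=C[C@@H]1COC(C)(C)O1 | starting material
9 | methyl 3-{(2R)-2-[(4S)-2,2-dimethyl-1,3-dioxolan-4-yl]-2-hydroxy-1-[3-methoxy-4-(SEM-oxy)phenyl]ethoxy}-4-fluoro-5-methoxybenzoate, both C1 epimers (formed as its cesium alkoxide, drawn as the alcohol) | COc1cc(C(Oc2cc(C(=O)OC)cc(OC)c2F)[C@@H](O)[C@@H]2COC(C)(C)O2)ccc1OCOCC[Si](C)(C)C | intermediate
10 | methyl (3R)-3-[(4S)-2,2-dimethyl-1,3-dioxolan-4-yl]-5-methoxy-2-[3-methoxy-4-(SEM-oxy)phenyl]-2,3-dihydro-1,4-benzodioxine-7-carboxylate, mixture of C2 (C7′) epimers | COc1cc(C2Oc3cc(C(=O)OC)cc(OC)c3O[C@H]2[C@@H]4COC(C)(C)O4)ccc1OCOCC[Si](C)(C)C | intermediate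
11 | methyl (2S,3R)-3-[(4S)-2,2-dimethyl-1,3-dioxolan-4-yl]-2-(4-hydroxy-3-methoxyphenyl)-5-methoxy-2,3-dihydro-1,4-benzodioxine-7-carboxylate (trans; 3R has the geometry of 8′S in the target) | COc1cc([C@@H]2Oc3cc(C(=O)OC)cc(OC)c3O[C@H]2[C@@H]4COC(C)(C)O4)ccc1O | intermediate
12 | methyl (2S,3S)-3-[(1S)-1,2-dihydroxyethyl]-2-(4-hydroxy-3-methoxyphenyl)-5-methoxy-2,3-dihydro-1,4-benzodioxine-7-carboxylate | COc1cc([C@@H]2Oc3cc(C(=O)OC)cc(OC)c3O[C@H]2[C@@H](O)CO)ccc1O | intermediate
13 | methyl (2S,3R)-3-formyl-2-(4-hydroxy-3-methoxyphenyl)-5-methoxy-2,3-dihydro-1,4-benzodioxine-7-carboxylate | COc1cc([C@@H]2Oc3cc(C(=O)OC)cc(OC)c3O[C@H]2C=O)ccc1O | intermediate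
14 | 4-[(2S,3S)-3,7-bis(hydroxymethyl)-5-methoxy-2,3-dihydro-1,4-benzodioxin-2-yl]-2-methoxyphenol | COc1cc([C@@H]2Oc3cc(CO)cc(OC)c3O[C@H]2CO)ccc1O | intermediate
15 | (2S,3S)-3-(hydroxymethyl)-2-(4-hydroxy-3-methoxyphenyl)-5-methoxy-2,3-dihydro-1,4-benzodioxine-7-carbaldehyde | COc1cc([C@@H]2Oc3cc(C=O)cc(OC)c3O[C@H]2CO)ccc1O | intermediate
16 | (7′S,8′S)-nocomtal, (E)-3-[(2S,3S)-3-(hydroxymethyl)-2-(4-hydroxy-3-methoxyphenyl)-5-methoxy-2,3-dihydro-1,4-benzodioxin-7-yl]prop-2-enal | COc1cc([C@@H]2Oc3cc(/C=C/C=O)cc(OC)c3O[C@H]2CO)ccc1O | target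

**Step count and risks**

Total steps: 10. Longest linear sequence: 9 steps (1 → 3 → 6 → 7 → 10 → 11 → 12 → 14 → 15 → 16; the branch from 4 is equally long).

Steps most likely to fail:

1. Step 5 (Proposed new method). The electron-rich α-aryloxybenzyl radical may resist reduction to the carbanion and instead dimerise or abstract hydrogen. If ring closure lags, the alkoxide may epimerise or self-condense aldehyde 8, and the facial selectivity of the addition may be modest. Fallback with known chemistry, setting out from acid 7 and returning at 9 and then 10: acid 7 is converted (DCC, 2-mercaptopyridine N-oxide, dark) into its N-hydroxypyridine-2-thione ester, the Barton ester F1. Visible-light photolysis gives by decarboxylative rearrangement the 2-pyridyl O,S-acetal F2, and oxidation (mCPBA, NaHCO3) gives the α-aryloxybenzyl 2-pyridyl sulfone F3. Samarium diiodide Barbier coupling of F3 with 8 (THF, rt), as practised on anomeric pyridyl sulfones in C-glycoside synthesis, gives alcohol 9 through a non-basic samarium alkoxide that leaves 8 configurationally intact. Isolated 9 is then cyclised in a separate SNAr step (Cs2CO3, DMF, 60 °C) to 10.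

2. Step 6. SEM cleavage by fluoride may be sluggish, and the quinone methide may be intercepted by water or fluoride or may tautomerise to a ring-opened enol ether instead of re-closing. Fallback, setting out from 10 and returning at 12: wet trifluoroacetic acid in CH2Cl2 (0 °C to rt) removes the SEM group and the acetonide and equilibrates C7′ through the p-hydroxybenzyl cation, which can only re-close to the six-membered ring. The trans diol 12 is then separated from its C8′-epimeric trans diastereomer at this stage. This fallback makes no compound outside the list (entry F0).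

3. Step 8. Periodate may oxidise the free guaiacol unit to an o-quinone in competition with glycol cleavage, and the α-aryloxy aldehyde may epimerise before reduction. Fallback, setting out from 11 and returning at 14: the phenol is acetylated (Ac2O, pyridine) to aryl acetate F4, and the acetonide is hydrolysed (aqueous AcOH) to diol acetate F5. Periodate cleavage then gives aldehyde acetate F6 without risk to the masked phenol, and LiAlH4 reduces the aldehyde and the methyl ester and cleaves the acetate in the same operation to give 14.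

Further compounds
F1 | step 5 | Barton ester of 7, 2-thioxopyridin-1(2H)-yl 2-[2-fluoro-3-methoxy-5-(methoxycarbonyl)phenoxy]-2-[3-methoxy-4-(SEM-oxy)phenyl]acetate | O=C(ON1C=CC=CC1=S)C(Oc1cc(C(=O)OC)cc(OC)c1F)c1ccc(OCOCC[Si](C)(C)C)c(OC)c1
F2 | step 5 | methyl 4-fluoro-3-methoxy-5-{[3-methoxy-4-(SEM-oxy)phenyl](pyridin-2-ylsulfanyl)methoxy}benzoate | COC(=O)c1cc(OC)c(F)c(OC(Sc2ccccn2)c2ccc(OCOCC[Si](C)(C)C)c(OC)c2)c1
F3 | step 5 | methyl 4-fluoro-3-methoxy-5-{[3-methoxy-4-(SEM-oxy)phenyl](pyridin-2-ylsulfonyl)methoxy}benzoate | COC(=O)c1cc(OC)c(F)c(OC(c2ccc(OCOCC[Si](C)(C)C)c(OC)c2)S(=O)(=O)c2ccccn2)c1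
F0 | step 6 | none | none
F4 | step 8 | phenol acetate of 11 | COc1cc([C@@H]2Oc3cc(C(=O)OC)cc(OC)c3O[C@H]2[C@@H]4COC(C)(C)O4)ccc1OC(C)=O
F5 | step 8 | phenol acetate of 12 | COc1cc([C@@H]2Oc3cc(C(=O)OC)cc(OC)c3O[C@H]2[C@@H](O)CO)ccc1OC(C)=O
F6 | step 8 | phenol acetate of 13 | COc1cc([C@@H]2Oc3cc(C(=O)OC)cc(OC)c3O[C@H]2C=O)ccc1OC(C)=O
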